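**Strategy.** Everything rests on unzipping the drimane core at C4–C5 and C9–C10 (drimane numbering) to an open-chain (5R,10R)-5-acetoxy-10,11-epoxyfarnesyl ether of umbelliferone. One titanocene-mediated radical cascade opens the epoxide, closes ring A and then ring B, and terminates by β-hydride elimination to the C8=C12 methylene. It exploits the C3-oxygenated, C4-gem-dimethyl end of ring A, the trans C5–C10 fusion and the C8 exo-methylene/C9 aryloxymethyl pattern of ring B, the imprint of a head-to-tail (E,E)-farnesyl chain. The C6 acetoxy carbon rides in as a preset allylic stereocentre that sits equatorial in the chair–chair fold. The coumarin is carried intact; C3 is finally inverted by oxidation and bulky-hydride reduction.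

Key step: step 7

Remark (numbering): open-chain compounds are numbered as farnesyl chains (C1 = CH2O); bicyclic compounds use drimane numbering (ring A = C1–C5 and C10; ring B = C5–C10; C11 = CH2OAr; C12 = exocyclic CH2).

Remark (assumption): the (R,R)-bisphosphoramide of step 2 is taken to direct the dienol ether to the Re face of the enal, as 5R requires; if its sense of induction is the opposite, the (S,S)-catalyst is used.

Step 1
Reactants: 1 ethyl 3-methylbut-2-enoate
Product: 3 tert-butyl[(1-ethoxy-3-methylbuta-1,3-dien-1-yl)oxy]dimethylsilane, via lithium dienolate 2 (not isolated)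
Conditions: LiN(i-Pr)2, THF, −78 °C; then TBSCl, DMPU, −78 °C to rt
Reagents that add atoms: tert-butyldimethylsilyl chloride, CC(C)(C)[Si](C)(C)Cl
Why: Kinetic γ-deprotonation of the senecioate by LiN(i-Pr)2 gives the cross-conjugated lithium dienolate, which is silylated on oxygen (silyl ketene acetal formation); no stereocentre is formed.

Step 2
Reactants: 3 tert-butyl[(1-ethoxy-3-methylbuta-1,3-dien-1-yl)oxy]dimethylsilane; 4 geranial
Product: 5 ethyl (2E,5R,6E)-5-hydroxy-3,7,11-trimethyldodeca-2,6,10-trienoate
Conditions: SiCl4 (1.1 equiv), (R,R)-bisphosphoramide (binaphthyl-2,2'-diamine-derived, pentane-1,5-diyl-linked, 5 mol%), i-Pr2NEt (10 mol%), CH2Cl2, −78 °C; aq NaHCO3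
Reagents that add atoms: none
Why: Catalytic enantioselective vinylogous Mukaiyama aldol addition under Lewis-base activation of SiCl4: the chiral bisphosphoramide-bound trichlorosilyl cation activates the enal, the dienol ether attacks through its unhindered γ-carbon on the Re face to set C5 as R, and the conjugated 2E-enoate is formed.

Step 3
Reactants: 5 ethyl (2E,5R,6E)-5-hydroxy-3,7,11-trimethyldodeca-2,6,10-trienoate
Product: 6 (2E,5R,6E)-3,7,11-trimethyldodeca-2,6,10-triene-1,5-diol
Conditions: i-Bu2AlH (3.5 equiv), CH2Cl2, −78 °C; aq Rochelle salt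
Reagents that add atoms: none
Why: 1,2-Reduction of the α,β-unsaturated ester to the allylic alcohol by the aluminium hydride at low temperature (ester reduction); the alkenes and the C5 stereocentre are untouched.

Step 4
Reactants: 6 (2E,5R,6E)-3,7,11-trimethyldodeca-2,6,10-triene-1,5-diol; 7 umbelliferone (7-hydroxy-2H-chromen-2-one)
Product: 8 7-{[(2E,5R,6E)-5-hydroxy-3,7,11-trimethyldodeca-2,6,10-trien-1-yl]oxy}-2H-chromen-2-one
Conditions: PPh3, DIAD, THF, 0 °C (1.0 equiv of 7)
Reagents that add atoms: none
Why: Mitsunobu etherification: the acidic phenol displaces the alkoxyphosphonium of the unhindered primary allylic alcohol by SN2, whereas the secondary C5 carbinol next to a trisubstituted alkene is activated far more slowly, so C5 keeps its configuration.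

Step 5
Reactants: 8 7-{[(2E,5R,6E)-5-hydroxy-3,7,11-trimethyldodeca-2,6,10-trien-1-yl]oxy}-2H-chromen-2-one
Product: 9 (2E,5R,6E)-3,7,11-trimethyl-1-[(2-oxo-2H-chromen-7-yl)oxy]dodeca-2,6,10-trien-5-yl acetate
Conditions: Ac2O, pyridine, DMAP (cat.), CH2Cl2, 0 °C to rt
Reagents that add atoms: acetic anhydride, CC(=O)OC(C)=O
Why: DMAP-catalysed O-acylation of the secondary allylic alcohol with retention at C5 installs the acetate of the target.

Step 6
Reactants: 9 (2E,5R,6E)-3,7,11-trimethyl-1-[(2-oxo-2H-chromen-7-yl)oxy]dodeca-2,6,10-trien-5-yl acetate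
Product: 10 (2E,5R,6E)-9-[(2R)-3,3-dimethyloxiran-2-yl]-3,7-dimethyl-1-[(2-oxo-2H-chromen-7-yl)oxy]nona-2,6-dien-5-yl acetate (the 5R,10R epoxide)
Conditions: D-fructose-derived ketone of the Shi epoxidation (30 mol%), KHSO5 (Oxone), K2CO3, Bu4NHSO4, Na2B4O7 buffer (pH 10.5), MeCN/dimethoxymethane/H2O, 0 °C
Reagents that add atoms: potassium peroxymonosulfate (KHSO5), [K+].[O-]S(=O)(=O)OO
Why: Shi asymmetric epoxidation: the chiral dioxirane formed from the ketone and KHSO5 transfers oxygen through a spiro transition state to the most electron-rich alkene, the terminal one, the other two being deactivated by their allylic acetoxy and aryloxy groups, and the D-fructose-derived catalyst sets C10 as R.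

Step 7
Reactants: 10 the (5R,10R) epoxide
Product: 11 7-{[(3R,5S,6R,9R,10S)-6-acetoxy-3-hydroxydrim-8(12)-en-11-yl]oxy}-2H-chromen-2-one (3-epi-isofeterin; 3-OH equatorial)
Conditions: Cp2TiCl2 (2.5 equiv), Mn dust, THF, rt (green Cp2TiCl solution), added slowly to 10 in THF (0.01 M), rt; 1 M HCl work-up
Reagents that add atoms: none
Why: Cp2TiCl (trivalent titanium) opens the epoxide by single-electron transfer at the more substituted carbon to give the tertiary C4 radical bearing the C3 titanoxy group; this adds 6-endo-trig to the central alkene (ring A, bond C4–C5), the resulting tertiary C10 radical adds 6-endo-trig to the allylic-ether alkene (ring B, bond C9–C10), and the tertiary C8 radical is captured by a second Cp2TiCl and loses β-hydride from the methyl to give the C8=C12 methylene. The closest known reaction type is the titanocene-mediated reductive epoxypolyene cyclization of epoxyfarnesyl esters to 3-hydroxydrim-8(12)-enes. Both rings close through a chair–chair fold: C3 keeps the epoxide configuration with the titanoxy group equatorial, which fixes the face of attack at C5; the E geometry of the central alkene with equatorial closure gives the trans C5–C10 fusion, and the E geometry of the terminal alkene places C11 equatorial at C9. The preset C6 acetoxy group lies equatorial in this fold with its C–H bond eclipsing the alkene, which minimises allylic 1,3-strain with the C10 methyl, so the 5R and 10R centres are matched. The step needs completion of the cascade over premature capture of the C10 radical, exocyclic over endocyclic elimination, and survival of the oxygen functions. Slow addition keeps Cp2TiCl dilute, elimination toward the unhindered methyl is sterically preferred, and the acetate and aryl ether sit two carbons away from every radical or titanium-bearing carbon, so β-scission and β-elimination are excluded.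

Step 8
Reactants: 11 3-epi-isofeterin
Product: 12 7-{[(5S,6R,9R,10S)-6-acetoxy-3-oxodrim-8(12)-en-11-yl]oxy}-2H-chromen-2-one
Conditions: Dess–Martin periodinane, NaHCO3, CH2Cl2, 0 °C to rt
Reagents that add atoms: none
Why: Dess–Martin oxidation of the equatorial secondary alcohol to the ketone under buffered, non-epimerising conditions; acetate, exocyclic alkene and coumarin are inert.

Step 9
Reactants: 12 the 3-ketone
Product: 13 isofeterin, 7-{[(3S,5S,6R,9R,10S)-6-acetoxy-3-hydroxydrim-8(12)-en-11-yl]oxy}-2H-chromen-2-one
Conditions: LiBH(s-Bu)3 (L-Selectride, 1.2 equiv), THF, −78 °C; aq NH4Cl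
Reagents that add atoms: none
Why: Diastereoselective ketone reduction under steric approach control: the bulky trialkylborohydride avoids the axial trajectory and attacks C3 equatorially, giving the axial 3S alcohol, while low temperature and near-stoichiometric hydride spare the acetate and the coumarin.

**Compound list**

1 | ethyl 3-methylbut-2-enoate | CCOC(=O)C=C(C)C | starting material
2 | lithium dienolate of 1 (lithium 1-ethoxy-3-methylbuta-1,3-dien-1-olate) | [Li+].C=C(C)C=C([O-])OCC | intermediate
3 | tert-butyl[(1-ethoxy-3-methylbuta-1,3-dien-1-yl)oxy]dimethylsilane (ketene-acetal geometry not defined) | C=C(C)C=C(OCC)O[Si](C)(C)C(C)(C)C | intermediate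
4 | geranial, (2E)-3,7-dimethylocta-2,6-dienal | O=C/C=C(\C)CCC=C(C)C | starting material
5 | ethyl (2E,5R,6E)-5-hydroxy-3,7,11-trimethyldodeca-2,6,10-trienoate | CCOC(=O)/C=C(\C)C[C@@H](O)/C=C(\C)CCC=C(C)C | intermediate
6 | (2E,5R,6E)-3,7,11-trimethyldodeca-2,6,10-triene-1,5-diol | OC/C=C(\C)C[C@@H](O)/C=C(\C)CCC=C(C)C | intermediate
7 | umbelliferone, 7-hydroxy-2H-chromen-2-one | O=c1ccc2ccc(O)cc2o1 | starting material
8 | 7-{[(2E,5R,6E)-5-hydroxy-3,7,11-trimethyldodeca-2,6,10-trien-1-yl]oxy}-2H-chromen-2-one | O=c1ccc2ccc(OC/C=C(\C)C[C@@H](O)/C=C(\C)CCC=C(C)C)cc2o1 | intermediate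
9 | (2E,5R,6E)-3,7,11-trimethyl-1-[(2-oxo-2H-chromen-7-yl)oxy]dodeca-2,6,10-trien-5-yl acetate | O=c1ccc2ccc(OC/C=C(\C)C[C@@H](OC(C)=O)/C=C(\C)CCC=C(C)C)cc2o1 | intermediate
10 | (2E,5R,6E)-9-[(2R)-3,3-dimethyloxiran-2-yl]-3,7-dimethyl-1-[(2-oxo-2H-chromen-7-yl)oxy]nona-2,6-dien-5-yl acetate | O=c1ccc2ccc(OC/C=C(\C)C[C@@H](OC(C)=O)/C=C(\C)CC[C@H]3OC3(C)C)cc2o1 | intermediate
11 | 3-epi-isofeterin, 7-{[(3R,5S,6R,9R,10S)-6-acetoxy-3-hydroxydrim-8(12)-en-11-yl]oxy}-2H-chromen-2-one | C=C1C[C@@H](OC(C)=O)[C@@H]2C(C)(C)[C@H](O)CC[C@@]2(C)[C@@H]1COc1ccc2ccc(=O)oc2c1 | intermediate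
12 | 7-{[(5S,6R,9R,10S)-6-acetoxy-3-oxodrim-8(12)-en-11-yl]oxy}-2H-chromen-2-one | C=C1C[C@@H](OC(C)=O)[C@@H]2C(C)(C)C(=O)CC[C@@]2(C)[C@@H]1COc1ccc2ccc(=O)oc2c1 | intermediate
13 | isofeterin, 7-{[(3S,5S,6R,9R,10S)-6-acetoxy-3-hydroxydrim-8(12)-en-11-yl]oxy}-2H-chromen-2-one | C=C1C[C@@H](OC(C)=O)[C@@H]2C(C)(C)[C@@H](O)CC[C@@]2(C)[C@@H]1COc1ccc2ccc(=O)oc2c1 | target

**Total step count:** 9. **Longest linear sequence:** 9 steps (from ethyl 3-methylbut-2-enoate; geranial and umbelliferone enter as purchased).

**Steps most likely to fail**

Step 7. The cascade may be interrupted after ring A by premature capture of the C10 radical, the epoxide may be reductively deoxygenated, or facial control may erode at the acetoxy-substituted alkene. The fallback leaves the radical manifold for the cationic one. It sets out from 10: MeAlCl2 in CH2Cl2 at −90 °C should trigger a Lewis-acid epoxy-polyene bicyclization through the same chair–chair fold. Proton loss from the C8 cation should then give 11 after separation from ring-alkene isomers, where the route is rejoined. This fallback makes no new compound (F0).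

Step 9. Conjugate hydride addition to the coumarin pyranone, or cleavage of the acetate, may compete with reduction of the hindered ketone. The fallback replaces substrate control by catalyst control. It sets out from 12: a Corey–Bakshi–Shibata reduction with (R)-B-methyl oxazaborolidine (20 mol%) and catecholborane in toluene at −78 °C should deliver hydride to the same face, with quaternary C4 as the large group. Boranes are inert to the lactone and the ester, and the route is rejoined at 13. This fallback makes no new compound (F0).

Step 2. Enantiofacial discrimination may be poor with the β,β-disubstituted enal, or geranial may degrade under the chlorosilane Lewis acid. The fallback sets C5 by asymmetric reduction instead of by the aldol. The aldol is run without chiral catalyst (BF3·OEt2, CH2Cl2, −78 °C) and the material is carried through steps 3 and 4. The fallback then sets out from 8 of insufficient enantiopurity: MnO2 (CH2Cl2, rt) oxidises the allylic alcohol to the dienone 7-{[(2E,6E)-3,7,11-trimethyl-5-oxododeca-2,6,10-trien-1-yl]oxy}-2H-chromen-2-one F1. (S)-B-Methyl oxazaborolidine with catecholborane (toluene, −78 °C) should reduce F1 1,2 with the alkenyl group as the large substituent, returning (5R)-8, where the route is rejoined.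

**Further compounds**

F0 | step 7 | none | none
F0 | step 9 | none | none
F1 | step 2 | 7-{[(2E,6E)-3,7,11-trimethyl-5-oxododeca-2,6,10-trien-1-yl]oxy}-2H-chromen-2-one | O=c1ccc2ccc(OC/C=C(\C)CC(=O)/C=C(\C)CCC=C(C)C)cc2o1
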